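The route rests on cutting the C4–C5 bond of the cyclohexane ring. The key step exploits the fact that the rest, quaternary C1 (O1, carboxyl carbon C7) with the arms C2–C3 and C6–C5 ending in oxygenated carbons, is the skeleton of citric acid; only C4 must be added. An amine-catalysed intramolecular aldol addition forms C4–C5, closes the six-membered carbocycle and sets the trans-4,5-diol in one operation. Its precursor is a single-enantiomer 1,3-dioxolan-4-one (O1 and C7 tied by an acetone ketal) whose C1 carries a CH2CHO arm and a CH2C(=O)CH2OH arm. In the resulting 3-dehydroquinate only O4 and O5 are free, so both p-coumaroyl groups go on before C3 is reduced.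

Key step: step 7

The catalyst of step 3 is used as the pseudo-enantiomer that furnishes the (S)-hemithioester, and correlation settles the choice. Atom labels C1–C7 and O1–O5 follow quinic acid in every compound (C7 = carboxyl carbon, O3 cis to O4, O5 trans to O4 and cis to C7).

Step 1
Reactants: 1 citric acid (anhydrous); 2 2,2-dimethoxypropane
Product: 3 2,2'-(2,2-dimethyl-5-oxo-1,3-dioxolane-4,4-diyl)diacetic acid (achiral; O1 and C7 joined through CMe2)
Conditions: Me2C(OMe)2 (3 equiv), p-TsOH·H2O (2 mol %), acetone, rt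
Reagents that add atoms: 2,2-dimethoxypropane 2, COC(C)(C)OC
Why: Acid-catalysed transketalisation of an α-hydroxy acid to a 1,3-dioxolan-4-one: only O1 and its geminal carboxyl C7 can share a five-membered ring, which leaves the two CH2CO2H arms free and equivalent, and the acetone ketal is preferred to a formaldehyde acetal because it falls off in dilute acid at the end, where base would shift the esters.

Step 2
Reactants: 3 2,2'-(2,2-dimethyl-5-oxo-1,3-dioxolane-4,4-diyl)diacetic acid
Product: 4 2,2-dimethyl-1,3,8-trioxaspiro[4.5]decane-4,7,9-trione (spiro glutaric-type anhydride, achiral)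
Conditions: (CF3CO)2O (1.5 equiv), MeCN, 0 °C → rt; evaporate
Reagents that add atoms: none
Why: Dehydrative cyclisation through a mixed trifluoroacetic anhydride: with C7 locked, the two arm carboxyls can only close the six-membered anhydride, and the low temperature avoids β-elimination of O1.

Step 3
Reactants: 4 2,2-dimethyl-1,3,8-trioxaspiro[4.5]decane-4,7,9-trione; 5 phenylmethanethiol
Product: 6 2-[(4S)-4-[2-(benzylsulfanyl)-2-oxoethyl]-2,2-dimethyl-5-oxo-1,3-dioxolan-4-yl]acetic acid (thioester on the C6–C5 arm, acid on the C2–C3 arm)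
Conditions: BnSH (1.1 equiv), 3,5-bis(trifluoromethyl)phenyl thiourea of 9-amino(9-deoxy)epi-quinidine or of 9-amino(9-deoxy)epi-quinine (10 mol %, the one that gives the drawn configuration), MTBE/THF, −20 °C
Reagents that add atoms: phenylmethanethiol 5, SCc1ccccc1
Why: Organocatalytic desymmetrising thiolysis of a prochiral cyclic anhydride: the bifunctional alkaloid catalyst hydrogen-bonds one of the two enantiotopic anhydride carbonyls while its quinuclidine activates the thiol, which sets C1 and delivers one arm as an acid and the other as a thioester that can later be reduced selectively.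

Step 4
Reactants: 6 2-[(4S)-4-[2-(benzylsulfanyl)-2-oxoethyl]-2,2-dimethyl-5-oxo-1,3-dioxolan-4-yl]acetic acid; 7 (trimethylsilyl)diazomethane
Product: 10 S-benzyl 2-[(4S)-4-(3-diazo-2-oxopropyl)-2,2-dimethyl-5-oxo-1,3-dioxolan-4-yl]ethanethioate, via acid chloride 8 (not isolated), via C-silyl diazoketone 9 (not isolated)
Conditions: (COCl)2, cat. DMF, CH2Cl2, 0 °C; evaporate cold; TMSCHN2 (2.2 equiv), THF/MeCN 1:1, 0 °C; aqueous work-up, SiO2
Reagents that add atoms: (trimethylsilyl)diazomethane 7, C[Si](C)(C)C=[N+]=[N-]; oxalyl chloride (chlorine of 8 only), O=C(Cl)C(=O)Cl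
Why: Acylation of a diazoalkane by an acid chloride (first stage of the Arndt–Eistert sequence): C-acylation of 7 brings in C4, the second equivalent of 7 takes up the hydrogen chloride, the C-silyl group is lost on work-up, and C1 is not touched.

Step 5
Reactants: 10 S-benzyl 2-[(4S)-4-(3-diazo-2-oxopropyl)-2,2-dimethyl-5-oxo-1,3-dioxolan-4-yl]ethanethioate
Product: 12 S-benzyl 2-[(4S)-4-(3-hydroxy-2-oxopropyl)-2,2-dimethyl-5-oxo-1,3-dioxolan-4-yl]ethanethioate, via trifluoroacetate 11 (not isolated)
Conditions: TFA (2 equiv), CH2Cl2, 0 °C; evaporate with toluene; THF/pH 7 phosphate buffer, 0 °C → rt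
Reagents that add atoms: trifluoroacetic acid, OC(=O)C(F)(F)F
Why: Acidolysis of an α-diazoketone (protonation at C4, then SN2 displacement of nitrogen by trifluoroacetate) avoids metal carbenoids that O1 could trap, and the activated trifluoroacetate is then hydrolysed at neutral pH without harm to thioester or dioxolanone.

Step 6
Reactants: 12 S-benzyl 2-[(4S)-4-(3-hydroxy-2-oxopropyl)-2,2-dimethyl-5-oxo-1,3-dioxolan-4-yl]ethanethioate
Product: 13 (5R)-5-(3-hydroxy-2-oxopropyl)-2,2-dimethyl-5-(2-oxoethyl)-1,3-dioxolan-4-one (keto aldehyde, used at once)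
Conditions: Et3SiH (3 equiv), 10 % Pd/C, acetone, rt; filtration, short SiO2 column
Reagents that add atoms: none
Why: Fukuyama reduction: palladium inserts only into the C–S bond and the acyl-palladium species is intercepted by the silane, so the reaction stops at the aldehyde under neutral conditions and leaves ketone, primary alcohol and dioxolanone alone, which no hydride reduction of an O-ester arm could promise.

Step 7
Reactants: 13 (5R)-5-(3-hydroxy-2-oxopropyl)-2,2-dimethyl-5-(2-oxoethyl)-1,3-dioxolan-4-one
Product: 14 (5R,8S,9R)-8,9-dihydroxy-2,2-dimethyl-1,3-dioxaspiro[4.5]decane-4,7-dione (3-dehydroquinic acid 1-O,7-isopropylidene ketal; 1R,4S,5R in quinate numbering; O4 and O5 trans-diequatorial, O5 cis to C7)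
Conditions: O-tert-butyl-D-threonine (20 mol %), NMP (0.05 M), 4 °C → rt
Reagents that add atoms: none
Why: Proposed new method: the primary amine condenses with the C3 ketone of 13, the imine tautomerises to the (Z)-enamine C3=C4 that is held by an N–H···O4 hydrogen bond, C4 adds to the C5 aldehyde activated by the carboxyl group of the catalyst, and hydrolysis of the iminium ion releases 14 and the amine. The closest known reaction types are Hajos–Parrish-type 6-enolendo cyclisations run with primary amino acids on substituted donor carbons, the intermolecular syn-selective aldol addition of hydroxyacetone under the same catalyst class, and the base-induced closure of hexos-5-uloses to inososes; an enamine-catalysed closure through an oxygen-bearing donor carbon is the untested part. The only ring formed, the cyclohexanone C1–C6, closes in the 6-(enolendo)-exo-trig mode through a chair. C4 is controlled by the catalyst, whose carboxyl group guides the aldehyde to one face of the enamine: the D-series gives (3S,4R)-syn-diols from hydroxyacetone, the pattern that corresponds to 4S,5R here. C5 is controlled by the chair, in which O4 of the Z-enamine and the aldehyde oxygen are equatorial while the C1 centre places O1 axial and C7 equatorial, so O5 ends trans to O4 and cis to C7, and reversible enamine formation and retro-aldol cleavage let cis-diols drain towards this diequatorial isomer. The step needs C4 as the sole nucleophile and an intact C1: attack of C2 on C5 or of C6 on C3 would close a cyclobutane, and the dioxolanone blocks retro-aldol cleavage at C1 as well as lactol and lactone formation by tying up O1 and C7.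

Step 8
Reactants: 14 (5R,8S,9R)-8,9-dihydroxy-2,2-dimethyl-1,3-dioxaspiro[4.5]decane-4,7-dione; 15 (E)-4-acetoxycinnamic acid
Product: 16 (1R,4S,5R)-4,5-bis-O-[(E)-4-acetoxycinnamoyl]-3-dehydroquinic acid 1-O,7-isopropylidene ketal
Conditions: 15 (3 equiv), EDC·HCl (3 equiv), DMAP (0.3 equiv), CH2Cl2, 0 °C → rt
Reagents that add atoms: (E)-4-acetoxycinnamic acid 15, CC(=O)Oc1ccc(/C=C/C(=O)O)cc1
Why: Steglich-type carbodiimide esterification: O4 and O5 are the only hydroxyls of 14, and the excess carboxylic acid and the hydrochloride of the carbodiimide keep the medium buffered, so the β-acyloxy ketone never meets free base and C4 and C5 keep their configuration.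

Step 9
Reactants: 16 (1R,4S,5R)-4,5-bis-O-[(E)-4-acetoxycinnamoyl]-3-dehydroquinic acid 1-O,7-isopropylidene ketal
Product: 17 (1S,3R,4R,5R)-4,5-bis-O-[(E)-4-acetoxycinnamoyl]quinic acid 1-O,7-isopropylidene ketal (3-OH axial, cis to O4)
Conditions: (S)-Me-CBS (0.5 equiv), BH3·SMe2 (1.2 equiv), THF, −40 → −20 °C; MeOH quench, cold dilute HCl wash
Reagents that add atoms: none
Why: Corey–Bakshi–Shibata reduction: the oxazaborolidine binds the ketone on the side of the small C2 methylene and delivers hydride to the face that carries O5 and C7, the equatorial trajectory that the axial O1 also leaves open, which gives the axial (3R)-alcohol under non-basic conditions that spare esters and enoates and give no alkoxide that could pull the O4 acyl group over to O3.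

Step 10
Reactants: 17 (1S,3R,4R,5R)-4,5-bis-O-[(E)-4-acetoxycinnamoyl]quinic acid 1-O,7-isopropylidene ketal
Product: 18 target, (1S,3R,4R,5R)
Conditions: 2 M aq. HCl/THF 1:3, rt
Reagents that add atoms: water, O
Why: Acid-catalysed hydrolysis: the ketal-type dioxolanone and the two aryl acetates are cleaved much faster than the conjugated esters on the hindered secondary O4 and O5, and the acidic medium suppresses acyl migration to the free cis O3, so no stereocentre and no ester position changes.

Compound list
1 | citric acid | OC(=O)CC(O)(CC(=O)O)C(=O)O | starting material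
2 | 2,2-dimethoxypropane | COC(C)(C)OC | starting material
3 | 2,2'-(2,2-dimethyl-5-oxo-1,3-dioxolane-4,4-diyl)diacetic acid | O=C1OC(C)(C)OC1(CC(=O)O)CC(=O)O | intermediate
4 | 2,2-dimethyl-1,3,8-trioxaspiro[4.5]decane-4,7,9-trione | O=C1OC(C)(C)OC12CC(=O)OC(=O)C2 | intermediate
5 | phenylmethanethiol | SCc1ccccc1 | starting material
6 | 2-[(4S)-4-[2-(benzylsulfanyl)-2-oxoethyl]-2,2-dimethyl-5-oxo-1,3-dioxolan-4-yl]acetic acid | O=C1OC(C)(C)O[C@]1(CC(=O)SCc2ccccc2)CC(=O)O | intermediate
7 | (trimethylsilyl)diazomethane | C[Si](C)(C)C=[N+]=[N-] | starting material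
8 | acid chloride of 6 (C1 unchanged in space) | O=C1OC(C)(C)O[C@]1(CC(=O)SCc2ccccc2)CC(=O)Cl | intermediate
9 | S-benzyl 2-[(4S)-4-[3-diazo-2-oxo-3-(trimethylsilyl)propyl]-2,2-dimethyl-5-oxo-1,3-dioxolan-4-yl]ethanethioate | O=C1OC(C)(C)O[C@]1(CC(=O)SCc2ccccc2)CC(=O)C(=[N+]=[N-])[Si](C)(C)C | intermediate
10 | S-benzyl 2-[(4S)-4-(3-diazo-2-oxopropyl)-2,2-dimethyl-5-oxo-1,3-dioxolan-4-yl]ethanethioate | O=C1OC(C)(C)O[C@]1(CC(=O)SCc2ccccc2)CC(=O)C=[N+]=[N-] | intermediate
11 | S-benzyl 2-[(4S)-2,2-dimethyl-5-oxo-4-[2-oxo-3-(trifluoroacetoxy)propyl]-1,3-dioxolan-4-yl]ethanethioate | O=C1OC(C)(C)O[C@]1(CC(=O)SCc2ccccc2)CC(=O)COC(=O)C(F)(F)F | intermediate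
12 | S-benzyl 2-[(4S)-4-(3-hydroxy-2-oxopropyl)-2,2-dimethyl-5-oxo-1,3-dioxolan-4-yl]ethanethioate | O=C1OC(C)(C)O[C@]1(CC(=O)SCc2ccccc2)CC(=O)CO | intermediate
13 | (5R)-5-(3-hydroxy-2-oxopropyl)-2,2-dimethyl-5-(2-oxoethyl)-1,3-dioxolan-4-one | O=C1OC(C)(C)O[C@]1(CC=O)CC(=O)CO | intermediate
14 | (5R,8S,9R)-8,9-dihydroxy-2,2-dimethyl-1,3-dioxaspiro[4.5]decane-4,7-dione | O[C@@H]1C(=O)C[C@]2(OC(C)(C)OC2=O)C[C@H]1O | intermediate
15 | (E)-4-acetoxycinnamic acid | CC(=O)Oc1ccc(/C=C/C(=O)O)cc1 | starting material
16 | (1R,4S,5R)-4,5-bis-O-[(E)-4-acetoxycinnamoyl]-3-dehydroquinic acid 1-O,7-isopropylidene ketal | O=C(/C=C/c1ccc(OC(C)=O)cc1)O[C@@H]1C(=O)C[C@]2(OC(C)(C)OC2=O)C[C@H]1OC(=O)/C=C/c1ccc(OC(C)=O)cc1 | intermediate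
17 | (1S,3R,4R,5R)-4,5-bis-O-[(E)-4-acetoxycinnamoyl]quinic acid 1-O,7-isopropylidene ketal | O=C(/C=C/c1ccc(OC(C)=O)cc1)O[C@@H]1[C@H](O)C[C@]2(OC(C)(C)OC2=O)C[C@H]1OC(=O)/C=C/c1ccc(OC(C)=O)cc1 | intermediate
18 | target, (1S,3R,4R,5R) | O=C(/C=C/c1ccc(O)cc1)O[C@@H]1[C@H](O)C[C@@](O)(C(=O)O)C[C@H]1OC(=O)/C=C/c1ccc(O)cc1 | target

Total step count: 10. Longest linear sequence: 10 steps (1 to 18); 2, 5, 7 and 15 are bought.

Steps most likely to fail

1. Step 7 (bears the label).
- What may go wrong:
  - The closure may discriminate poorly between the two chairs that differ in the orientation of O1 and C7, which means weak facial selectivity relative to C1.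
  - The catalyst may form the enamine of the aldehyde arm and expel O1 by β-elimination.
  - The ketol may dehydrate.
  - O4 or the catalyst nitrogen may slowly open the dioxolanone.
- Fallback with known chemistry, setting out from 12 and coming back at 14: 12 is treated with TBSOTf (2.2 equiv) and Et3N in CH2Cl2 (−78 → 0 °C), which silylates O4 and enolises the ketone towards the oxygenated carbon to give the (Z)-bis(silyloxy)alkene thioester F1. Fukuyama reduction (Et3SiH, Pd/C, acetone) unmasks the enol silane aldehyde F2. BF3·OEt2 in CH2Cl2 at −78 °C then closes the same C4–C5 bond by an intramolecular Mukaiyama aldol addition to the 4-O-TBS ketol F3, at which stage diastereomers can be separated by chromatography. HF·pyridine in THF at 0 °C removes the silyl ether and gives 14.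

2. Step 3.
- What may go wrong:
  - The ring oxygen and the lactone carbonyl on the prochiral carbon differ little in size, so discrimination of the enantiotopic anhydride carbonyls may be weak.
  - Reversible loss of thiol from the carboxylate form may erode the enantiomeric purity.
- Fallback by classical resolution, setting out from 4 and coming back at 6: 4 is opened with 5 and catalytic DABCO in THF to the racemic hemithioester F4. This is resolved by fractional crystallisation of its salt with a tertiary amine that cannot be acylated, N,N-dimethyl-1-phenylethylamine (whichever enantiomer gives the less soluble salt with the S acid), as the diastereomerically pure ammonium salt F5. Partition between cold dilute HCl and EtOAc frees 6.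

3. Step 8.
- What may go wrong:
  - Once O5 is acylated, deprotonation at C4 can trigger β-elimination of the C5 acyloxy group.
  - Loss of O1 and aromatisation can follow that elimination.
  - The α-ketol may isomerise through its enediol.
- Fallback that acylates only after the ketone is gone, setting out from 14 and coming back at 17. It also bypasses step 9 and its risk of acyl migration. 14 is bridged with TIPDSCl2 and imidazole (DMF, 0 °C) to the 4,5-O-disiloxanediyl ketone F6, whose silyl ethers are poor leaving groups and hold the diol diequatorial. L-Selectride (THF, −78 °C, AcOH quench) attacks from the equatorial side and gives the axial 3-alcohol F7. 4-Methoxybenzyl trichloroacetimidate with catalytic La(OTf)3 in toluene gives the 3-O-PMB ether F8. HF·pyridine (THF, 0 °C) frees the 3-O-PMB 4,5-diol F9. EDC·HCl/DMAP with 15 gives the 3-O-PMB bis-ester F10. DDQ in CH2Cl2/pH 7 buffer removes the PMB group and gives 17.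

Further compounds
F1 | step 7 | S-benzyl 2-[(4S)-4-[(Z)-2,3-bis(tert-butyldimethylsilyloxy)prop-2-enyl]-2,2-dimethyl-5-oxo-1,3-dioxolan-4-yl]ethanethioate | O=C1OC(C)(C)O[C@]1(CC(=O)SCc2ccccc2)C/C(O[Si](C)(C)C(C)(C)C)=C/O[Si](C)(C)C(C)(C)C
F2 | step 7 | (5S)-5-[(Z)-2,3-bis(tert-butyldimethylsilyloxy)prop-2-enyl]-2,2-dimethyl-5-(2-oxoethyl)-1,3-dioxolan-4-one | O=C1OC(C)(C)O[C@]1(CC=O)C/C(O[Si](C)(C)C(C)(C)C)=C/O[Si](C)(C)C(C)(C)C
F3 | step 7 | (5R,8S,9R)-8-(tert-butyldimethylsilyloxy)-9-hydroxy-2,2-dimethyl-1,3-dioxaspiro[4.5]decane-4,7-dione | CC(C)(C)[Si](C)(C)O[C@@H]1C(=O)C[C@]2(OC(C)(C)OC2=O)C[C@H]1O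
F4 | step 3 | racemic 2-[4-[2-(benzylsulfanyl)-2-oxoethyl]-2,2-dimethyl-5-oxo-1,3-dioxolan-4-yl]acetic acid | O=C1OC(C)(C)OC1(CC(=O)SCc2ccccc2)CC(=O)O
F5 | step 3 | N,N-dimethyl-1-phenylethylammonium salt of 6 (one diastereomer; the SMILES omits the configuration of the amine) | O=C1OC(C)(C)O[C@]1(CC(=O)SCc2ccccc2)CC(=O)[O-].CC([NH+](C)C)c1ccccc1
F6 | step 8 | 4,5-O-(1,1,3,3-tetraisopropyldisiloxane-1,3-diyl)-3-dehydroquinic acid 1-O,7-isopropylidene ketal | CC(C)[Si]3(C(C)C)O[C@@H]1C(=O)C[C@]2(OC(C)(C)OC2=O)C[C@H]1O[Si](C(C)C)(C(C)C)O3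
F7 | step 8 | 4,5-O-(1,1,3,3-tetraisopropyldisiloxane-1,3-diyl)quinic acid 1-O,7-isopropylidene ketal (3-OH axial) | CC(C)[Si]3(C(C)C)O[C@@H]1[C@H](O)C[C@]2(OC(C)(C)OC2=O)C[C@H]1O[Si](C(C)C)(C(C)C)O3
F8 | step 8 | 3-O-(4-methoxybenzyl)-4,5-O-(1,1,3,3-tetraisopropyldisiloxane-1,3-diyl)quinic acid 1-O,7-isopropylidene ketal | CC(C)[Si]3(C(C)C)O[C@@H]1[C@H](OCc4ccc(OC)cc4)C[C@]2(OC(C)(C)OC2=O)C[C@H]1O[Si](C(C)C)(C(C)C)O3
F9 | step 8 | 3-O-(4-methoxybenzyl)quinic acid 1-O,7-isopropylidene ketal | O[C@@H]1[C@H](OCc3ccc(OC)cc3)C[C@]2(OC(C)(C)OC2=O)C[C@H]1O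
F10 | step 8 | 4,5-bis-O-[(E)-4-acetoxycinnamoyl]-3-O-(4-methoxybenzyl)quinic acid 1-O,7-isopropylidene ketal | O=C(/C=C/c1ccc(OC(C)=O)cc1)O[C@@H]1[C@H](OCc3ccc(OC)cc3)C[C@]2(OC(C)(C)OC2=O)C[C@H]1OC(=O)/C=C/c1ccc(OC(C)=O)cc1
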